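The target is cut at C7–C11 of the trans-fused γ-lactone (ring O6–C12–C11–C7–C6; germacrane numbering, C2 the hemiketal carbon). It carries O6, C11 and O8 on three adjacent carbons of the ten-membered ring, with C11 trans to both oxygens. That triad is what an O6-bound phosphonoacetate anion leaves when it opens a cis-7,8-epoxide at C7 from the rear. One operation forms C7–C11, closes the lactone, sets C7 and frees the C8 hydroxyl; phosphorus remains as the handle for C13. The precursor is the oxygen-bridged ten-membered ring (C2 methyl ketal, both exocyclic methylenes) with the cis-7,8-epoxide on the face of the O6 diethylphosphonoacetate.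

Key step: step 17

Numbering used: ring carbons C1–C10; C2 is the (hemi)ketal carbon, joined through the bridging oxygen O5 to C5; C4=C15 and C10=C14 are the exocyclic methylenes; O6 is the lactone oxygen; C7 carries C11 (C12 carbonyl, C13 methylene); O8 is the oxygen on C8.

Assumption: in step 12 the two C2 anomers of the methyl ketal interconvert in acidic methanol; only the anomer with C1 and C6 cis on the oxolane can bridge, and it is the one drawn and carried on.

Remark on the chemistry: the key step uses a halide-free sodium amide base so that no external nucleophile competes for the oxirane. C2 stays a methyl ketal until the last step so that no ketone α-protons and no hemiketal hydroxyl are exposed to base or acylation.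

Step 1
Reactants: 1 diethyl L-tartrate
Product: 2 diethyl (2R,3R)-2-hydroxy-3-(4-methoxybenzyloxy)butanedioate
Conditions: PMBCl, Ag2O, CH2Cl2, rt, dark
Reagents that add atoms: 4-methoxybenzyl chloride, COc1ccc(CCl)cc1
Why: Ag2O-mediated Williamson mono-etherification of a C2-symmetric diol under neutral conditions should stop after one alkylation (the hydroxyls are homotopic, so only one mono-ether exists) and cannot epimerise the α-oxy ester centres; this is what later tells O5 (PMB ether) from O6.

Step 2
Reactants: 2 mono-PMB tartrate
Product: 3 ethyl (2R,3S)-3,4-dihydroxy-2-(4-methoxybenzyloxy)butanoate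
Conditions: BH3·SMe2, NaBH4 (5 mol %), THF, 0 °C to rt; MeOH, aqueous work-up
Reagents that add atoms: none
Why: hydroxyl-directed chemoselective borane reduction, in which the free hydroxyl forms an alkoxyborane that delivers hydride only to the neighbouring ester, so the ester beside the PMB ether (future C4) survives and no stereocentre is touched.

Step 3
Reactants: 3 diol ester
Product: 5 (2S,3S)-3-(4-methoxybenzyloxy)-4-(trimethylsilylmethyl)pent-4-ene-1,2-diol, via bis(silylmethyl) carbinol 4 (not isolated)
Conditions: Me3SiCH2MgCl (6 equiv), CeCl3, THF, −78 °C to rt; then SiO2, CH2Cl2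
Reagents that add atoms: (trimethylsilyl)methylmagnesium chloride, C[Si](C)(C)C[Mg]Cl
Why: cerium-mediated double addition of the silylmethyl Grignard reagent to the ester followed by acid-promoted Peterson elimination of the tertiary β-silyl carbinol should give the 2-substituted allylsilane, placing C3 and C15 on C4 in one operation; the weakly basic organocerium should not enolise toward C5, and the free hydroxyls (or the derived γ-lactone) only consume extra reagent.

Step 4
Reactants: 5 allylsilane diol
Product: 7 trimethyl{(3S)-3-(4-methoxybenzyloxy)-2-methylidene-3-[(2S)-oxiran-2-yl]propyl}silane, via primary tosylate 6 (not isolated)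
Conditions: NaH, N-tosylimidazole, THF, 0 °C to rt
Reagents that add atoms: none
Why: one-pot diol-to-epoxide conversion (selective sulfonylation of the primary alkoxide, then 3-exo-tet Williamson closure by the secondary alkoxide), in which the C6–O bond is never broken, so C6 keeps its configuration.

Step 5
Reactants: 7 terminal epoxide
Product: 8 (3S,4S)-4-(4-methoxybenzyloxy)-5-(trimethylsilylmethyl)hexa-1,5-dien-3-ol
Conditions: Me3S+ I− (4 equiv), n-BuLi (3.8 equiv), THF, −10 °C to rt
Reagents that add atoms: trimethylsulfonium iodide, C[S+](C)C.[I-]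
Why: epoxide-to-allylic-alcohol methylenation with dimethylsulfonium methylide (the ylide opens the oxirane at CH2 and a second ylide triggers α′,β-elimination of Me2S) turns the terminal epoxide into the C6 carbinol bearing the C7 vinyl group without touching C6.

Step 6
Reactants: 8 allylic alcohol
Product: 9 (3S,4S)-3-(tert-butyldimethylsilyloxy)-4-(4-methoxybenzyloxy)-5-(trimethylsilylmethyl)hexa-1,5-diene
Conditions: TBSCl, imidazole, DMAP (cat.), DMF, rt
Reagents that add atoms: tert-butyldimethylsilyl chloride, CC(C)(C)[Si](C)(C)Cl
Why: standard silylation of a secondary alcohol; O6 must be masked so that only O5 can later close the ketal and so that no C6 alkoxide can displace the allylic bromide made next.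

Step 7
Reactants: 9 allylsilane silyl ether
Product: 10 (3S,4S)-5-(bromomethyl)-3-(tert-butyldimethylsilyloxy)-4-(4-methoxybenzyloxy)hexa-1,5-diene
Conditions: NBS, propylene oxide, CH2Cl2, −78 °C
Reagents that add atoms: N-bromosuccinimide, BrN1C(=O)CCC1=O
Why: electrophilic bromodesilylation of an allylsilane (SE2′: bromine adds to the methylene terminus and the β-silyl cation loses silicon); the allylsilane is far more nucleophilic than the vinyl group or the anisyl ring, and the allylic transposition is degenerate for this 2-substituted allyl unit.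

Step 8
Reactants: 10 allylic bromide; 11 1,3-dithiane
Product: 13 (3S,4S)-3-(tert-butyldimethylsilyloxy)-5-(1,3-dithian-2-ylmethyl)-4-(4-methoxybenzyloxy)hexa-1,5-diene, via 2-lithio-1,3-dithiane 12 (not isolated)
Conditions: n-BuLi, THF, −30 °C; then 10, −78 to −30 °C
Reagents that add atoms: none
Why: Corey–Seebach alkylation, in which the lithiated dithiane (C2 as acyl-anion equivalent) displaces the primary allylic bromide by SN2 and creates C2–C3.

Step 9
Reactants: 14 3-chloro-2-(chloromethyl)prop-1-ene
Product: 15 2-(chloromethyl)penta-1,4-diene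
Conditions: CH2=CHMgBr (1 equiv), CuI (5 mol %), THF, −30 to 0 °C; 14 in threefold excess; distillation
Reagents that add atoms: vinylmagnesium bromide, C=C[Mg]Br
Why: copper-catalysed allylic substitution of one chloride by the vinyl Grignard reagent (SN2 and SN2′ paths give the same product for this symmetrical allyl unit), with excess dichloride limiting double substitution; the product carries C1, C10, C14, C9 and C8.

Step 10
Reactants: 13 monoalkyl dithiane; 15 allylic chloride
Product: 17 (3S,4S)-3-(tert-butyldimethylsilyloxy)-4-(4-methoxybenzyloxy)-5-{[2-(2-methylidenepent-4-en-1-yl)-1,3-dithian-2-yl]methyl}hexa-1,5-diene, via lithiated dithiane 16 (not isolated)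
Conditions: t-BuLi, THF/HMPA (10:1), −78 °C, 10 min; then 15, −78 to −40 °C
Reagents that add atoms: none
Why: second Corey–Seebach alkylation, in which brief low-temperature lithiation of the 2-alkyl dithiane (kinetically favoured over the ether C–H bonds) and SN2 capture by the allylic chloride form C1–C2 and complete the chain C1–C10 with both methylenes in place.

Step 11
Reactants: 17 dialkyl dithiane
Product: 18 (3S,4S)-3-(tert-butyldimethylsilyloxy)-4-(4-methoxybenzyloxy)-5,9-dimethylidenedodeca-1,11-dien-7-one
Conditions: MeI, CaCO3, MeCN/H2O (9:1), 45 °C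
Reagents that add atoms: water, O
Why: alkylative hydrolysis of the dithiane (S-methylation, then hydrolysis of the sulfonium thioacetal) under carbonate buffering unveils the C2 ketone without acid or base strong enough to pull the two β,γ-methylenes into conjugation.

Step 12
Reactants: 18 ketone
Product: 20 (2S,5S)-2-[(1S)-1-(tert-butyldimethylsilyloxy)prop-2-en-1-yl]-5-methoxy-3-methylidene-5-(2-methylidenepent-4-en-1-yl)oxolane, via hydroxy ketone 19 (not isolated)
Conditions: DDQ, CH2Cl2/pH 7 buffer, 0 °C; then PPTS, MeOH, rt
Reagents that add atoms: methanol, CO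
Why: oxidative PMB cleavage frees only O5–H, which adds to the C2 ketone (5-exo-trig), and acid-catalysed exchange in methanol converts the hemiketal into the methyl ketal; with O6 silylated the six-membered alternative is excluded, and C2 is set under equilibrium control, the anomer with C1 and C6 cis being carried on while its epimer is returned to the same conditions.

Step 13
Reactants: 20 diene methyl ketal
Product: 21 (1S,2S,3Z,8S)-2-(tert-butyldimethylsilyloxy)-8-methoxy-6,10-dimethylidene-11-oxabicyclo[6.2.1]undec-3-ene
Conditions: Cl2(PCy3)2Ru=CHPh (first-generation Grubbs catalyst, 10 mol %), CH2Cl2 (1 mM), reflux, Ar sparge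
Reagents that add atoms: none
Why: ring-closing metathesis of the two monosubstituted vinyl groups forms C7=C8; the cis-2,5-disubstituted oxolane holds the chain ends together, the bridged ten-membered ring can hold only a Z olefin, the catalyst should enter at the unhindered C8 vinyl (from where the only small-ring alternative, onto the C4 methylene, would need a bridgehead double bond), and this phosphine catalyst is chosen because it engages 1,1-disubstituted olefins only sluggishly.

Step 14
Reactants: 21 bicyclic silyl ether
Product: 22 (1S,2S,3Z,8S)-8-methoxy-6,10-dimethylidene-11-oxabicyclo[6.2.1]undec-3-en-2-ol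
Conditions: TBAF, THF, 0 °C to rt
Reagents that add atoms: none
Why: fluoride-mediated desilylation frees the C6 allylic alcohol; the ketal and the three olefins are inert to fluoride.

Step 15
Reactants: 22 allylic alcohol
Product: 23 syn-epoxy alcohol (cis-7,8-epoxide of 22 with the oxirane oxygen on the ring face of the 6-hydroxyl)
Conditions: VO(acac)2 (5 mol %), t-BuOOH (1.2 equiv), CH2Cl2, 0 °C
Reagents that add atoms: tert-butyl hydroperoxide, CC(C)(C)OO
Why: hydroxyl-directed epoxidation, in which the vanadium alkoxide of O6 delivers the peroxide oxygen intramolecularly to the adjacent Z olefin; this should give the cis-epoxide on the O6 face (the usual outcome for medium-ring Z-allylic alcohols) and sets C7 and C8 together, while the homoallylic C4 methylene and the remote C10 methylene react far more slowly.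

Step 16
Reactants: 23 syn-epoxy alcohol; 24 diethylphosphonoacetic acid
Product: 25 6-O-(diethylphosphonoacetyl) ester of 23
Conditions: DCC, DMAP (cat.), CH2Cl2, 0 °C to rt
Reagents that add atoms: none
Why: Steglich esterification under neutral conditions acylates the hindered C6 hydroxyl without forming the alkoxide, so neither Payne rearrangement nor epoxide opening can intervene.

Step 17
Reactants: 25 epoxy phosphonoacetate
Product: 26 α-(diethoxyphosphoryl) trans-fused γ-lactone with free 8-hydroxyl and C2 methyl ketal (C11 epimers)
Conditions: NaN(SiMe3)2 (1.05 equiv), THF, −78 to 0 °C; AcOH/THF quench at −40 °C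
Reagents that add atoms: none
Why: The amide base removes a proton from the phosphonoacetate CH2 (the only acidic site) and the stabilised carbanion C11 attacks the epoxide carbon C7 from the face opposite the C7–O bond (intramolecular SN2 alkylation), after which the C8 alkoxide is protonated by the newly acidic C11–H, so the product rests as its phosphonate-stabilised enolate until the acetic acid quench. The closest known reaction types are the lactone-forming opening of epoxides by phosphonoacetate and malonate anions and the 5-exo opening of 2,3-epoxy alcohol carbamates at the carbon next to the carbinol. The one ring closed, the γ-lactone O6–C12–C11–C7–C6, forms in the 5-exo-tet mode, the breaking C7–O bond lying outside the new ring. The one new stereocentre, C7, is fixed by inversion in this stereospecific step, so C11 ends trans to O8 and, because step 15 placed the oxirane on the O6 face, trans to O6 as well (C11 itself stays epimeric and is erased in step 18). The step needs attack at C7 and not at C8, and needs the lactone to stay on O6: the three-atom tether anchored on C6 reaches C7 through a five-membered transition state (C8 would require the six-membered endo mode), the ten-membered ring can place C6–O6 anti to the C7–O bond as a trans-fused lactone demands, and the enolate resting state plus the cold quench keep the C8 alkoxide from attacking C12 or phosphorus. No halide or other external nucleophile is present that could open the oxirane.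

Step 18
Reactants: 26 α-phosphono lactone
Product: 27 α-methylene trans-γ-lactone with free 8-hydroxyl and C2 methyl ketal
Conditions: K2CO3, 37 % aq. HCHO, THF, 0 °C to rt
Reagents that add atoms: formaldehyde, C=O
Why: Horner–Wadsworth–Emmons olefination of the α-phosphono lactone with formaldehyde installs C13 as the exocyclic methylene and removes the C11 stereocentre, the mild carbonate base keeping the lactone on O6.

Step 19
Reactants: 27 hydroxy α-methylene lactone; 28 tigloyl chloride
Product: 29 8-O-tiglate of 27 (C2 methyl ketal)
Conditions: DMAP, Et3N, CH2Cl2, 0 °C to rt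
Reagents that add atoms: none
Why: DMAP-catalysed acylation of the only free hydroxyl (C8) by the acid chloride, a standard esterification of hydroxylated α-methylene lactones; the E geometry of the tigloyl group is the stable one and is kept.

Step 20
Reactants: 29 tiglate methyl ketal
Product: 30 target CNP0307443.2
Conditions: PPTS, acetone/H2O (4:1), rt
Reagents that add atoms: water, O
Why: mild acid-catalysed hydrolysis of the bridgehead methyl ketal through the ring oxocarbenium ion returns the hemiketal, whose C2 configuration is dictated by the oxygen bridge; lactone, tiglate and methylenes should tolerate these conditions.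

Compound list

1 | diethyl L-tartrate, diethyl (2R,3R)-2,3-dihydroxybutanedioate | CCOC(=O)[C@H](O)[C@@H](O)C(=O)OCC | starting material
2 | diethyl (2R,3R)-2-hydroxy-3-(4-methoxybenzyloxy)butanedioate | CCOC(=O)[C@H](OCc1ccc(OC)cc1)[C@@H](O)C(=O)OCC | intermediate
3 | ethyl (2R,3S)-3,4-dihydroxy-2-(4-methoxybenzyloxy)butanoate | CCOC(=O)[C@H](OCc1ccc(OC)cc1)[C@@H](O)CO | intermediate
4 | (2S,3R)-3-(4-methoxybenzyloxy)-5-(trimethylsilyl)-4-(trimethylsilylmethyl)pentane-1,2,4-triol (not isolated) | C[Si](C)(C)CC(O)(C[Si](C)(C)C)[C@H](OCc1ccc(OC)cc1)[C@@H](O)CO | intermediate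
5 | (2S,3S)-3-(4-methoxybenzyloxy)-4-(trimethylsilylmethyl)pent-4-ene-1,2-diol | C[Si](C)(C)CC(=C)[C@H](OCc1ccc(OC)cc1)[C@@H](O)CO | intermediate
6 | primary 4-methylbenzenesulfonate of 5 (not isolated) | C[Si](C)(C)CC(=C)[C@H](OCc1ccc(OC)cc1)[C@@H](O)COS(=O)(=O)c1ccc(C)cc1 | intermediate
7 | trimethyl{(3S)-3-(4-methoxybenzyloxy)-2-methylidene-3-[(2S)-oxiran-2-yl]propyl}silane | C[Si](C)(C)CC(=C)[C@H](OCc1ccc(OC)cc1)[C@@H]1CO1 | intermediate
8 | (3S,4S)-4-(4-methoxybenzyloxy)-5-(trimethylsilylmethyl)hexa-1,5-dien-3-ol | C[Si](C)(C)CC(=C)[C@H](OCc1ccc(OC)cc1)[C@@H](O)C=C | intermediate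
9 | (3S,4S)-3-(tert-butyldimethylsilyloxy)-4-(4-methoxybenzyloxy)-5-(trimethylsilylmethyl)hexa-1,5-diene | C[Si](C)(C)CC(=C)[C@H](OCc1ccc(OC)cc1)[C@@H](O[Si](C)(C)C(C)(C)C)C=C | intermediate
10 | (3S,4S)-5-(bromomethyl)-3-(tert-butyldimethylsilyloxy)-4-(4-methoxybenzyloxy)hexa-1,5-diene | BrCC(=C)[C@H](OCc1ccc(OC)cc1)[C@@H](O[Si](C)(C)C(C)(C)C)C=C | intermediate
11 | 1,3-dithiane | C1CSCSC1 | starting material
12 | 2-lithio-1,3-dithiane (not isolated) | [Li]C1SCCCS1 | intermediate
13 | (3S,4S)-3-(tert-butyldimethylsilyloxy)-5-(1,3-dithian-2-ylmethyl)-4-(4-methoxybenzyloxy)hexa-1,5-diene | S1CCCSC1CC(=C)[C@H](OCc1ccc(OC)cc1)[C@@H](O[Si](C)(C)C(C)(C)C)C=C | intermediate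
14 | 3-chloro-2-(chloromethyl)prop-1-ene | C=C(CCl)CCl | starting material
15 | 2-(chloromethyl)penta-1,4-diene | C=CCC(=C)CCl | intermediate
16 | 2-lithio derivative of 13 (not isolated) | [Li]C1(SCCCS1)CC(=C)[C@H](OCc1ccc(OC)cc1)[C@@H](O[Si](C)(C)C(C)(C)C)C=C | intermediate
17 | (3S,4S)-3-(tert-butyldimethylsilyloxy)-4-(4-methoxybenzyloxy)-5-{[2-(2-methylidenepent-4-en-1-yl)-1,3-dithian-2-yl]methyl}hexa-1,5-diene | C=CCC(=C)CC1(SCCCS1)CC(=C)[C@H](OCc1ccc(OC)cc1)[C@@H](O[Si](C)(C)C(C)(C)C)C=C | intermediate
18 | (3S,4S)-3-(tert-butyldimethylsilyloxy)-4-(4-methoxybenzyloxy)-5,9-dimethylidenedodeca-1,11-dien-7-one | C=CCC(=C)CC(=O)CC(=C)[C@H](OCc1ccc(OC)cc1)[C@@H](O[Si](C)(C)C(C)(C)C)C=C | intermediate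
19 | (3S,4S)-3-(tert-butyldimethylsilyloxy)-4-hydroxy-5,9-dimethylidenedodeca-1,11-dien-7-one, in equilibrium with its cyclic hemiketal (not isolated) | C=CCC(=C)CC(=O)CC(=C)[C@H](O)[C@@H](O[Si](C)(C)C(C)(C)C)C=C | intermediate
20 | (2S,5S)-2-[(1S)-1-(tert-butyldimethylsilyloxy)prop-2-en-1-yl]-5-methoxy-3-methylidene-5-(2-methylidenepent-4-en-1-yl)oxolane (C1 and C6 cis on the oxolane) | C=C[C@H](O[Si](C)(C)C(C)(C)C)[C@H]1O[C@@](OC)(CC(=C)CC=C)CC1=C | intermediate
21 | (1S,2S,3Z,8S)-2-(tert-butyldimethylsilyloxy)-8-methoxy-6,10-dimethylidene-11-oxabicyclo[6.2.1]undec-3-ene (skeleton numbering: 2S,5S,6S, 7Z) | C=C1C/C=C\[C@H](O[Si](C)(C)C(C)(C)C)[C@H]2O[C@@](OC)(C1)CC2=C | intermediate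
22 | (1S,2S,3Z,8S)-8-methoxy-6,10-dimethylidene-11-oxabicyclo[6.2.1]undec-3-en-2-ol | C=C1C/C=C\[C@H](O)[C@H]2O[C@@](OC)(C1)CC2=C | intermediate
23 | cis-7,8-epoxide of 22, oxirane oxygen on the ring face of the 6-hydroxyl (skeleton numbering: 2S,5S,6R,7R,8S) | C=C1C[C@@H]2O[C@@H]2[C@H](O)[C@H]3O[C@@](OC)(C1)CC3=C | intermediate
24 | diethylphosphonoacetic acid | OC(=O)CP(=O)(OCC)OCC | starting material
25 | 6-O-(diethylphosphonoacetyl) ester of 23 (skeleton numbering: 2S,5S,6R,7S,8S), the key-step precursor | C=C1C[C@@H]2O[C@@H]2[C@H](OC(=O)CP(=O)(OCC)OCC)[C@H]3O[C@@](OC)(C1)CC3=C | intermediate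
26 | trans-fused α-(diethoxyphosphoryl) γ-lactone (O6–C12, C7–C11) with free 8-hydroxyl cis to O6 and trans to C11, C2 methyl ketal (2S,5S,6S,7R,8S; C11 epimers) | C=C1C[C@H](O)[C@H]2C(P(=O)(OCC)OCC)C(=O)O[C@@H]2[C@H]3O[C@@](OC)(C1)CC3=C | intermediate
27 | α-methylene trans-γ-lactone with free 8-hydroxyl, C2 methyl ketal (2S,5S,6S,7R,8S) | C=C1C[C@H](O)[C@H]2C(=C)C(=O)O[C@@H]2[C@H]3O[C@@](OC)(C1)CC3=C | intermediate
28 | tigloyl chloride, (E)-2-methylbut-2-enoyl chloride | C/C=C(\C)C(=O)Cl | starting material
29 | 8-O-tiglate of 27, C2 methyl ketal (2S,5S,6S,7R,8S) | C=C1C[C@H](OC(=O)/C(C)=C/C)[C@H]2C(=C)C(=O)O[C@@H]2[C@H]3O[C@@](OC)(C1)CC3=C | intermediate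
30 | CNP0307443.2: 8-O-tigloyl α-methylene trans-γ-lactone with the 2,5-oxygen-bridged C2 hemiketal (2S,5S,6S,7R,8S) | C=C1C[C@H](OC(=O)/C(C)=C/C)[C@H]2C(=C)C(=O)O[C@@H]2[C@H]2O[C@@](O)(C1)CC2=C | target

Total step count: 20. Longest linear sequence: 19 steps (steps 1–8 and 10–20; step 9 is a one-step side branch).

Steps most likely to fail

Step 17. The hindered, chelated phosphonate carbanion may fail to reach the rear of C7 inside the bridged ring, so that the epoxide is recovered; on forcing, the C8 alkoxide may attack phosphorus or C12 (phosphoryl transfer, lactone migration to O8). The fallback replaces the phosphonate-stabilised anion by a malonate and the olefination by a decarboxylative Mannich methylenation. It sets out from 23: DCC/DMAP esterification with allyl hydrogen malonate should give the 6-O-(allyl malonyl) ester F1. NaH in THF (0 °C to rt) then lets the smaller malonate anion, the classical carbon nucleophile for oxiranes and free of phosphorus, open the epoxide in the same 5-exo sense to the α-(allyloxycarbonyl) trans-lactone F2. Pd(PPh3)4 with morpholine removes the allyl group to give the α-carboxy lactone F3. Aqueous formaldehyde with Et2NH and AcOH/NaOAc then effects decarboxylative methylenation to 27, where the route is rejoined.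

Step 13. Strain in the bridged ten-membered ring may slow closure so much that intermolecular metathesis (oligomers) takes over, or that the catalyst re-enters at the C7 vinyl and closes onto the C10 methylene (a seven-membered ring). The fallback holds C14 back until after ring closure, so that no small ring can form and a more active catalyst can be used. It sets out from 13: lithiation (t-BuLi, THF/HMPA, −78 °C) and opening of 2-allyloxirane should give the C10 carbinol dithiane F4 (both C10 epimers; they converge later). MeI/CaCO3 then gives the hydroxy ketone F5. DDQ gives the dihydroxy ketone F6 (not isolated), and PPTS/MeOH closes the methyl ketal carbinol F7. Ring closure with (H2IMes)Cl2Ru=CH(C6H4-2-OiPr) (second-generation Hoveyda–Grubbs catalyst) in dilute toluene gives the bicyclic C10 alcohol F8. Dess–Martin periodinane (NaHCO3) gives the bicyclic C10 ketone F9, and Petasis methylenation with Cp2TiMe2 (toluene, 70 °C) gives 21, where the route is rejoined.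

Step 10. Proton transfer may compete with alkylation: lithiation next to the allylic PMB ether (followed by Wittig rearrangement), or quenching of the dithiane anion by the doubly allylic CH2 of 15. The fallback builds the ketone without strong base, by Barbier allylation and oxidation, and bypasses the dithiane. It sets out from 10 and 15: the Grignard reagent of 15 (Mg, THF) with paraformaldehyde should give 3-methylidenehex-5-en-1-ol F10. Dess–Martin periodinane (NaHCO3) gives 3-methylidenehex-5-enal F11, used crude. Indium-mediated Barbier coupling of 10 with F11 (In powder, THF/H2O) gives the C2 carbinol F12 (both epimers), and a second Dess–Martin oxidation gives 18, where the route is rejoined.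

Further compounds

F1 | step 17 | 6-O-(allyl malonyl) ester of syn-epoxy alcohol 23 | C=C1C[C@@H]2O[C@@H]2[C@H](OC(=O)CC(=O)OCC=C)[C@H]3O[C@@](OC)(C1)CC3=C
F2 | step 17 | α-(allyloxycarbonyl) trans-fused γ-lactone with free 8-hydroxyl, C2 methyl ketal (C11 epimers) | C=C1C[C@H](O)[C@H]2C(C(=O)OCC=C)C(=O)O[C@@H]2[C@H]3O[C@@](OC)(C1)CC3=C
F3 | step 17 | α-carboxy trans-fused γ-lactone with free 8-hydroxyl, C2 methyl ketal (C11 epimers) | C=C1C[C@H](O)[C@H]2C(C(=O)O)C(=O)O[C@@H]2[C@H]3O[C@@](OC)(C1)CC3=C
F4 | step 13 | (3S,4S)-3-(tert-butyldimethylsilyloxy)-5-{[2-(2-hydroxypent-4-en-1-yl)-1,3-dithian-2-yl]methyl}-4-(4-methoxybenzyloxy)hexa-1,5-diene (C10 epimers) | C=CCC(O)CC1(SCCCS1)CC(=C)[C@H](OCc1ccc(OC)cc1)[C@@H](O[Si](C)(C)C(C)(C)C)C=C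
F5 | step 13 | (3S,4S)-3-(tert-butyldimethylsilyloxy)-9-hydroxy-4-(4-methoxybenzyloxy)-5-methylidenedodeca-1,11-dien-7-one (C9 epimers) | C=CCC(O)CC(=O)CC(=C)[C@H](OCc1ccc(OC)cc1)[C@@H](O[Si](C)(C)C(C)(C)C)C=C
F6 | step 13 | (3S,4S)-3-(tert-butyldimethylsilyloxy)-4,9-dihydroxy-5-methylidenedodeca-1,11-dien-7-one (not isolated) | C=CCC(O)CC(=O)CC(=C)[C@H](O)[C@@H](O[Si](C)(C)C(C)(C)C)C=C
F7 | step 13 | methyl ketal as 20 but with a 2-hydroxypent-4-en-1-yl chain on the ketal carbon (C10 carbinol in place of the C10 methylene) | C=C[C@H](O[Si](C)(C)C(C)(C)C)[C@H]1O[C@@](OC)(CC(O)CC=C)CC1=C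
F8 | step 13 | bicyclic Z-olefin as 21 but with a C10 hydroxyl in place of the C10 methylene | OC1C/C=C\[C@H](O[Si](C)(C)C(C)(C)C)[C@H]2O[C@@](OC)(C1)CC2=C
F9 | step 13 | bicyclic Z-olefin as 21 but with a C10 ketone in place of the C10 methylene | O=C1C/C=C\[C@H](O[Si](C)(C)C(C)(C)C)[C@H]2O[C@@](OC)(C1)CC2=C
F10 | step 10 | 3-methylidenehex-5-en-1-ol | C=CCC(=C)CCO
F11 | step 10 | 3-methylidenehex-5-enal | C=CCC(=C)CC=O
F12 | step 10 | (3S,4S)-3-(tert-butyldimethylsilyloxy)-4-(4-methoxybenzyloxy)-5,9-dimethylidenedodeca-1,11-dien-7-ol (C7 epimers) | C=CCC(=C)CC(O)CC(=C)[C@H](OCc1ccc(OC)cc1)[C@@H](O[Si](C)(C)C(C)(C)C)C=C
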